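**Plan**
- Retrosynthesis: the aryl O-methyl and ester groups and the chain alkene (Wittig) go last; the saturated ring A and the C5–H come from the cis-fused C5 carbinol 19, which still has a C1=C2 bond and an allyl group on C4.
- Key cut: C2–C3 and C5–C10 together (plus C4–allyl). Carbinol 19 comes from allyl ether 16 of a cis-1-isopropenyl-2-vinylcyclohexenol by oxy-Cope shift, Claisen shift and transannular carbonyl-ene closure, so ring A is zipped onto a finished ring B.
- Enabling feature: across the C5–C10 fusion bond the target has C3–C4 on C5 and C1–C2 on C10, so C3=C4–C5(O)–C10–C1=C2 is a 3-oxy-1,5-diene. After the shift the quaternary C4 is the α-carbon of a C5 ketone and C2–H is the ene hydrogen.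
- Forward order: ring B from p-cresol (dearomatization, enantioselective conjugate benzylation with methylation, vinyl group, SmI2 deconjugation); then isopropenyl addition, O-allylation, the cascade (ring A), C5 deoxygenation, chain extension, ring A hydrogenation, demethylation.
- Stereochemistry: C9 from the copper catalyst; C10 by aldol addition anti to C9; the C5 carbinol by α-face addition; C4 by chirality transfer (C5/C10 centres → planar-chiral enol ether → Claisen); C10 re-formed under control of C9; C5–H by α-face hydrogen transfer to the C5 radical.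

Key step: step 9

Remark: locants C1–C10 are those of the decalin of the target (C4 carries CH3 and the side chain, C5/C10 are the ring-fusion carbons, C8 the methyl-bearing alkene carbon, C9 the arylmethyl-bearing carbon) and are also used for the monocyclic precursors; β is the face of the C10 methyl group.
Assumption: the sense of induction of the ligand in step 2 cannot be predicted with certainty, so both ligand enantiomers are screened and the one giving the (5R) ketone 6 is used.

Step 1
Reactants: 1 p-cresol
Product: 2 4-methoxy-4-methylcyclohexa-2,5-dien-1-one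
Conditions: PhI(OAc)2, MeOH, 0 °C
Reagents that add atoms: methanol (CO)
Why: Oxidative dearomatization of a para-alkylphenol with a hypervalent iodine diacetate in methanol (para-quinol ether formation) is standard and should give the symmetric dienone whose C8 already carries the methyl group and a leaving group for the later C7=C8 bond.

Step 2
Reactants: 2 4-methoxy-4-methylcyclohexa-2,5-dien-1-one; 3 4-bromo-2-(bromomethyl)-1-methoxybenzene
Product: 6 (5R)-5-(5-bromo-2-methoxybenzyl)-4-methoxy-4,6-dimethylcyclohex-2-en-1-one (mixture of C4/C6 epimers), via benzylic Grignard reagent 4 (not isolated), via magnesium dienolate 5 (not isolated)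
Conditions: 3, Mg, Et2O, 0 °C; then 2, CuBr·SMe2 (5 mol%), chiral Josiphos-type ferrocenyl diphosphine (6 mol%), t-BuOMe, −78 °C; then MeI, DMPU, −78 → 0 °C
Reagents that add atoms: iodomethane (CI)
Why: Copper-catalysed enantioselective conjugate addition of a Grignard reagent should desymmetrize the prochiral dienone, the chiral copper complex choosing the face of the β-carbon and so setting C9 (the C8 centre is lost in step 5, so its configuration does not matter), and the regiodefined magnesium enolate is C-methylated in the same flask.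

Step 3
Reactants: 6 (5R)-5-(5-bromo-2-methoxybenzyl)-4-methoxy-4,6-dimethylcyclohex-2-en-1-one
Product: 8 (5R,6S)-5-(5-bromo-2-methoxybenzyl)-6-(1-hydroxyethyl)-4-methoxy-4,6-dimethylcyclohex-2-en-1-one, via lithium dienolate 7 (not isolated)
Conditions: lithium diisopropylamide, THF, −78 °C; CH3CHO; AcOH quench at −78 °C
Reagents that add atoms: acetaldehyde (CC=O)
Why: Deprotonation can only occur at C10 because the other α-carbon is vinylic and the γ-carbon is quaternary, and the aldol addition should take place anti to the neighbouring C9 arylmethyl group (pseudo-axial by allylic strain in the enolate), which sets the C10 quaternary centre with methyl cis to the arylmethyl group.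

Step 4
Reactants: 8 (5R,6S)-5-(5-bromo-2-methoxybenzyl)-6-(1-hydroxyethyl)-4-methoxy-4,6-dimethylcyclohex-2-en-1-one
Product: 9 (5R,6R)-5-(5-bromo-2-methoxybenzyl)-6-ethenyl-4-methoxy-4,6-dimethylcyclohex-2-en-1-one
Conditions: Martin sulfurane (Ph2S[OC(CF3)2Ph]2), CH2Cl2, 0 °C → rt
Reagents that add atoms: none
Why: Dehydration of the secondary alcohol with Martin sulfurane can only run toward the methyl group because C10 is quaternary, so the 1-hydroxyethyl group should become the vinyl group (C1=C2).

Step 5
Reactants: 9 (5R,6R)-5-(5-bromo-2-methoxybenzyl)-6-ethenyl-4-methoxy-4,6-dimethylcyclohex-2-en-1-one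
Product: 11 (5S,6R)-5-(5-bromo-2-methoxybenzyl)-6-ethenyl-4,6-dimethylcyclohex-3-en-1-one, via samarium dienolate 10 (not isolated)
Conditions: SmI2 (2.5 equiv), THF–MeOH, −78 °C; pH 7 buffer
Reagents that add atoms: none
Why: Two-electron reduction of the enone by SmI2 with β-loss of the γ-methoxide (vinylogous α-alkoxy ketone cleavage) should give the dienolate, whose kinetic α-protonation delivers the deconjugated ketone with the C7=C8 bond in place; both C8 epimers converge.

Step 6
Reactants: 11 (5S,6R)-5-(5-bromo-2-methoxybenzyl)-6-ethenyl-4,6-dimethylcyclohex-3-en-1-one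
Product: 12 (1S,5S,6R)-5-(5-bromo-2-methoxybenzyl)-6-ethenyl-4,6-dimethyl-1-(prop-1-en-2-yl)cyclohex-3-en-1-ol
Conditions: isopropenylmagnesium bromide, CeCl3, THF, −78 °C
Reagents that add atoms: isopropenylmagnesium bromide (C=C(C)[Mg]Br)
Why: The weakly basic organocerium reagent (1,2-addition without enolization at the allylic C6) should attack the ketone from the α-face, anti to the axial C10 methyl group and away from the C9 arylmethyl group, which sets the C5 carbinol with hydroxyl cis to the C10 methyl group and the two alkenyl groups cis.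

Step 7
Reactants: 12 (1S,5S,6R)-5-(5-bromo-2-methoxybenzyl)-6-ethenyl-4,6-dimethyl-1-(prop-1-en-2-yl)cyclohex-3-en-1-ol
Product: 14 4-bromo-2-{[(1S,5S,6R)-5-(allyloxy)-6-ethenyl-2,6-dimethyl-5-(prop-1-en-2-yl)cyclohex-2-en-1-yl]methyl}-1-methoxybenzene, via sodium alkoxide 13 (not isolated)
Conditions: NaH, allyl bromide, Bu4NI (cat.), THF, 0 °C → rt
Reagents that add atoms: allyl bromide (C=CCBr)
Why: Williamson O-allylation of the tertiary sodium alkoxide at low temperature, where the anion-accelerated Cope shift of a hindered sodium alkoxide is slow, should give the allyl ether needed for the Claisen stage.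

Step 8
Reactants: 14 4-bromo-2-{[(1S,5S,6R)-5-(allyloxy)-6-ethenyl-2,6-dimethyl-5-(prop-1-en-2-yl)cyclohex-2-en-1-yl]methyl}-1-methoxybenzene
Product: 16 methyl 3-{[(1S,5S,6R)-5-(allyloxy)-6-ethenyl-2,6-dimethyl-5-(prop-1-en-2-yl)cyclohex-2-en-1-yl]methyl}-4-methoxybenzoate, via aryllithium 15 (not isolated)
Conditions: n-BuLi, THF, −78 °C; then ClCO2Me, −78 °C
Reagents that add atoms: methyl chloroformate (COC(=O)Cl)
Why: Bromine–lithium exchange is far faster than any reaction of the allyl ether or the alkenes at −78 °C, and acylation of the aryllithium puts the carboxyl carbon in place before the tin hydride step, which an aryl bromide would not survive.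

Step 9
Reactants: 16 methyl 3-{[(1S,5S,6R)-5-(allyloxy)-6-ethenyl-2,6-dimethyl-5-(prop-1-en-2-yl)cyclohex-2-en-1-yl]methyl}-4-methoxybenzoate
Product: 19 methyl 3-[(4β-allyl-5β-hydroxy-4α,8,10β-trimethyl-cis-1,7-octalin-9β-yl)methyl]-4-methoxybenzoate (cis-fused; C1=C2 and C7=C8), via ten-membered allyl enol ether 17 (not isolated), via ten-membered ketone 18 (not isolated)
Conditions: toluene (0.02 M), 220 °C, sealed vessel (microwave), base-washed glass, 2 h
Reagents that add atoms: none
Why: Heating should trigger a [3,3] oxy-Cope shift through a chair transition state with the C9 arylmethyl group pseudo-equatorial and the C5 isopropenyl group axial, which makes C2–C3, cuts C5–C10 and gives enol ether 17 with a ring-trans tetrasubstituted C4=C5 bond and a ring-cis C1=C10 bond; a Claisen shift of the O-allyl group to C4 then gives ketone 18, and a transannular carbonyl-ene reaction (hydrogen from C2 to oxygen) closes C5–C10. The closest known reaction type is the thermal tandem oxy-Cope/Claisen/ene reaction of allyl ethers of 1,2-dialkenylcyclohexanols. Ring A is closed in the ene step as a six-membered ring, 6-exo-trig at the C5 carbonyl and endo to the C1=C10 bond, through a boat-like bicyclo[2.2.2] array, and the same bond restores ring B. C4 is set by the Claisen shift on the outer face of the planar-chiral enol ether, whose sense is fixed by the C5 and C10 centres of 16 and which should not invert because neither alkene carbon carries hydrogen; C5 and C10 are set by the suprafacial ene step, in which the ring-cis alkene places the C10 methyl group cis to the new hydroxyl group and the pseudo-equatorial C9 substituent selects the face that restores the original C10 configuration. The step needs the exocyclic 3-oxy-1,5-diene to rearrange in preference to the two 1,5-dienes that contain the ring B alkene, which is secured because those would have to pass boat transition states to strained eight-membered rings, and it needs 1,6- rather than 1,5-transannular closure, which the allylic C2–H inside the forming six-membered ring provides.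

Step 10
Reactants: 19 methyl 3-[(4β-allyl-5β-hydroxy-4α,8,10β-trimethyl-cis-1,7-octalin-9β-yl)methyl]-4-methoxybenzoate
Product: 21 methyl oxalate of 19 (5β-O–CO–CO2CH3), via potassium alkoxide 20 (not isolated)
Conditions: KN(SiMe3)2, THF, −78 °C; ClC(O)CO2Me, −78 → 0 °C
Reagents that add atoms: methyl chlorooxoacetate (COC(=O)C(=O)Cl)
Why: The hindered tertiary alcohol should be acylated as its potassium alkoxide by the very electrophilic acid chloride, giving the tert-alkyl methyl oxalate needed for radical deoxygenation.

Step 11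
Reactants: 21 methyl oxalate of 19
Product: 22 methyl 3-[(4β-allyl-4α,8,10β-trimethyl-5α-H-trans-1,7-octalin-9β-yl)methyl]-4-methoxybenzoate
Conditions: Bu3SnH (high concentration), AIBN, toluene, 110 °C
Reagents that add atoms: none
Why: Radical deoxygenation of a tert-alkyl methyl oxalate with tin hydride should generate the planar C5 radical, which takes hydrogen from the α-face, opposite the β-oriented C10 methyl and C4 allyl groups, to give the trans ring fusion; with this inversion at C5 the allyl group becomes the axial 4β substituent of the target.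

Step 12
Reactants: 22 methyl 3-[(4β-allyl-4α,8,10β-trimethyl-5α-H-trans-1,7-octalin-9β-yl)methyl]-4-methoxybenzoate
Product: 24 primary alcohol (4β-(3-hydroxypropyl) analogue of 22), via alkylborane 23 (not isolated)
Conditions: 9-BBN, THF, 0 °C → rt; then H2O2, aq. NaOH, 0 °C
Reagents that add atoms: hydrogen peroxide (OO)
Why: 9-BBN hydroborates the monosubstituted terminal alkene much faster than the cis-disubstituted and trisubstituted ring alkenes, and oxidation should give the anti-Markovnikov primary alcohol.

Step 13
Reactants: 24 primary alcohol (4β-(3-hydroxypropyl) analogue of 22)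
Product: 25 methyl 3-{[4β-(3-hydroxypropyl)-4α,8,10β-trimethyl-5α-H-trans-7-octalin-9β-yl]methyl}-4-methoxybenzoate (ring A saturated)
Conditions: H2 (1 atm), RhCl(PPh3)3 (cat.), benzene, rt
Reagents that add atoms: none
Why: Homogeneous hydrogenation with RhCl(PPh3)3 reduces the cis-disubstituted C1=C2 bond far faster than the hindered trisubstituted C7=C8 bond, so ring A should be saturated selectively.

Step 14
Reactants: 25 methyl 3-{[4β-(3-hydroxypropyl)-4α,8,10β-trimethyl-5α-H-trans-7-octalin-9β-yl]methyl}-4-methoxybenzoate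
Product: 26 aldehyde (4β-(3-oxopropyl) analogue of 25)
Conditions: Dess–Martin periodinane, NaHCO3, CH2Cl2, 0 °C
Reagents that add atoms: none
Why: Dess–Martin oxidation of a primary alcohol under buffered conditions should give the aldehyde without touching the ester or the C7=C8 bond.

Step 15
Reactants: 26 aldehyde (4β-(3-oxopropyl) analogue of 25)
Product: 27 jaspic acid O-methyl ether methyl ester
Conditions: isopropyltriphenylphosphonium iodide, n-BuLi, THF, 0 °C; then 26, −78 °C → rt
Reagents that add atoms: isopropyltriphenylphosphonium iodide (CC(C)[P+](c1ccccc1)(c1ccccc1)c1ccccc1.[I-])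
Why: Wittig olefination with the non-stabilized isopropylidene ylide should build the trisubstituted chain alkene, the aldehyde reacting much faster than the aryl ester.

Step 16
Reactants: 27 jaspic acid O-methyl ether methyl ester
Product: 28 jaspic acid
Conditions: NaSEt (excess), DMF, 130 °C; then aq. HCl
Reagents that add atoms: none
Why: Thiolate SN2 attack on the two O-methyl groups should cleave the aryl methyl ether (activated by the para carboxyl group) and the methyl ester in one operation under non-acidic conditions that leave both trisubstituted alkenes alone.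

**Compound list**
1 | p-cresol (4-methylphenol) | Cc1ccc(O)cc1 | starting material
2 | 4-methoxy-4-methylcyclohexa-2,5-dien-1-one | COC1(C)C=CC(=O)C=C1 | intermediate
3 | 4-bromo-2-(bromomethyl)-1-methoxybenzene (5-bromo-2-methoxybenzyl bromide) | COc1ccc(Br)cc1CBr | starting material
4 | (5-bromo-2-methoxybenzyl)magnesium bromide | COc1ccc(Br)cc1C[Mg]Br | intermediate
5 | bromomagnesium dienolate formed by conjugate addition (C9 arylmethyl, C5 enolate) | Br[Mg]OC1=C[C@@H](Cc2cc(Br)ccc2OC)C(C)(OC)C=C1 | intermediate
6 | (5R)-5-(5-bromo-2-methoxybenzyl)-4-methoxy-4,6-dimethylcyclohex-2-en-1-one (epimers at C4 and C6 of this name) | CC1[C@@H](Cc2cc(Br)ccc2OC)C(C)(OC)C=CC1=O | intermediate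
7 | lithium dienolate of 6 (deprotonated at C10) | [Li]OC1=C(C)[C@@H](Cc2cc(Br)ccc2OC)C(C)(OC)C=C1 | intermediate
8 | (5R,6S)-5-(5-bromo-2-methoxybenzyl)-6-(1-hydroxyethyl)-4-methoxy-4,6-dimethylcyclohex-2-en-1-one (epimers at C4 and at the carbinol carbon) | CC(O)[C@]1(C)[C@@H](Cc2cc(Br)ccc2OC)C(C)(OC)C=CC1=O | intermediate
9 | (5R,6R)-5-(5-bromo-2-methoxybenzyl)-6-ethenyl-4-methoxy-4,6-dimethylcyclohex-2-en-1-one (both C4 epimers) | C=C[C@]1(C)[C@@H](Cc2cc(Br)ccc2OC)C(C)(OC)C=CC1=O | intermediate
10 | samarium dienolate (O–SmI2 at C5, C5=C6 and C7=C8) | C=C[C@]1(C)[C@@H](Cc2cc(Br)ccc2OC)C(C)=CC=C1O[Sm](I)I | intermediate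
11 | (5S,6R)-5-(5-bromo-2-methoxybenzyl)-6-ethenyl-4,6-dimethylcyclohex-3-en-1-one | C=C[C@]1(C)[C@@H](Cc2cc(Br)ccc2OC)C(C)=CCC1=O | intermediate
12 | (1S,5S,6R)-5-(5-bromo-2-methoxybenzyl)-6-ethenyl-4,6-dimethyl-1-(prop-1-en-2-yl)cyclohex-3-en-1-ol (OH cis to the C10 methyl, isopropenyl cis to vinyl) | C=C[C@]1(C)[C@@H](Cc2cc(Br)ccc2OC)C(C)=CC[C@]1(O)C(C)=C | intermediate
13 | sodium alkoxide of 12 | C=C[C@]1(C)[C@@H](Cc2cc(Br)ccc2OC)C(C)=CC[C@]1(O[Na])C(C)=C | intermediate
14 | 4-bromo-2-{[(1S,5S,6R)-5-(allyloxy)-6-ethenyl-2,6-dimethyl-5-(prop-1-en-2-yl)cyclohex-2-en-1-yl]methyl}-1-methoxybenzene (allyl ether of 12) | C=C[C@]1(C)[C@@H](Cc2cc(Br)ccc2OC)C(C)=CC[C@]1(OCC=C)C(C)=C | intermediate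
15 | aryllithium from 14 (Li in place of Br) | C=C[C@]1(C)[C@@H](Cc2cc([Li])ccc2OC)C(C)=CC[C@]1(OCC=C)C(C)=C | intermediate
16 | methyl 3-{[(1S,5S,6R)-5-(allyloxy)-6-ethenyl-2,6-dimethyl-5-(prop-1-en-2-yl)cyclohex-2-en-1-yl]methyl}-4-methoxybenzoate | C=C[C@]1(C)[C@@H](Cc2cc(C(=O)OC)ccc2OC)C(C)=CC[C@]1(OCC=C)C(C)=C | intermediate
17 | ten-membered allyl enol ether (C4=C5 ring-trans with O-allyl on C5, C1=C10 and C7=C8 ring-cis, C9 arylmethyl) | C=CCO/C1=C(C)\CC/C=C(C)\[C@@H](Cc2cc(C(=O)OC)ccc2OC)/C(C)=C\C1 | intermediate
18 | ten-membered ketone (C5=O, C4 quaternary with methyl and allyl, C1=C10 and C7=C8 ring-cis) | C=CC[C@@]1(C)CC/C=C(C)\[C@@H](Cc2cc(C(=O)OC)ccc2OC)/C(C)=C\CC1=O | intermediate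
19 | methyl 3-[(4β-allyl-5β-hydroxy-4α,8,10β-trimethyl-cis-1,7-octalin-9β-yl)methyl]-4-methoxybenzoate (cis-fused decalinol, C1=C2 and C7=C8) | C=CC[C@@]1(C)CC=C[C@]2(C)[C@@H](Cc3cc(C(=O)OC)ccc3OC)C(C)=CC[C@]12O | intermediate
20 | potassium alkoxide of 19 | C=CC[C@@]1(C)CC=C[C@]2(C)[C@@H](Cc3cc(C(=O)OC)ccc3OC)C(C)=CC[C@]12O[K] | intermediate
21 | methyl oxalate of 19 (5β-O–CO–CO2CH3) | C=CC[C@@]1(C)CC=C[C@]2(C)[C@@H](Cc3cc(C(=O)OC)ccc3OC)C(C)=CC[C@]12OC(=O)C(=O)OC | intermediate
22 | methyl 3-[(4β-allyl-4α,8,10β-trimethyl-5α-H-trans-1,7-octalin-9β-yl)methyl]-4-methoxybenzoate | C=CC[C@@]1(C)CC=C[C@]2(C)[C@@H](Cc3cc(C(=O)OC)ccc3OC)C(C)=CC[C@@H]12 | intermediate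
23 | B-alkyl-9-borabicyclo[3.3.1]nonane from 22 (boron on the terminal chain carbon) | C(CC[C@@]1(C)CC=C[C@]2(C)[C@@H](Cc3cc(C(=O)OC)ccc3OC)C(C)=CC[C@@H]12)B1C2CCCC1CCC2 | intermediate
24 | methyl 3-{[4β-(3-hydroxypropyl)-4α,8,10β-trimethyl-5α-H-trans-1,7-octalin-9β-yl]methyl}-4-methoxybenzoate | OCCC[C@@]1(C)CC=C[C@]2(C)[C@@H](Cc3cc(C(=O)OC)ccc3OC)C(C)=CC[C@@H]12 | intermediate
25 | methyl 3-{[4β-(3-hydroxypropyl)-4α,8,10β-trimethyl-5α-H-trans-7-octalin-9β-yl]methyl}-4-methoxybenzoate | OCCC[C@@]1(C)CCC[C@]2(C)[C@@H](Cc3cc(C(=O)OC)ccc3OC)C(C)=CC[C@@H]12 | intermediate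
26 | methyl 3-{[4β-(3-oxopropyl)-4α,8,10β-trimethyl-5α-H-trans-7-octalin-9β-yl]methyl}-4-methoxybenzoate | O=CCC[C@@]1(C)CCC[C@]2(C)[C@@H](Cc3cc(C(=O)OC)ccc3OC)C(C)=CC[C@@H]12 | intermediate
27 | jaspic acid O-methyl ether methyl ester | CC(C)=CCC[C@@]1(C)CCC[C@]2(C)[C@@H](Cc3cc(C(=O)OC)ccc3OC)C(C)=CC[C@@H]12 | intermediate
28 | jaspic acid | CC(C)=CCC[C@@]1(C)CCC[C@]2(C)[C@@H](Cc3cc(C(=O)O)ccc3O)C(C)=CC[C@@H]12 | target

Total step count: 16. Longest linear sequence: 16 steps (1 → 28; 3 enters in step 2).

**Steps most likely to fail**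

Step 9. At 220 °C the rearrangement may leave the chair pathway, the enol ether may lose its planar chirality before the Claisen shift (erosion of control at C4), or the skipped alkenes may migrate into conjugation. The fallback sets out from 12 and comes back at 19, and runs the three events stepwise at low temperature. Alcohol 12 is treated with KH and 18-crown-6 in THF at 0 °C (anion-accelerated oxy-Cope shift) and the ten-membered potassium enolate is C-allylated on its outer face with allyl bromide to give the bromo ten-membered ketone F2. Me2AlCl in CH2Cl2 at −78 °C then closes C5–C10 by a Lewis-acid-promoted transannular carbonyl-ene (Prins-type) reaction to the bromo cis-decalinol F3. Methoxycarbonylation of the aryl bromide (Pd(OAc)2, Xantphos, CO, MeOH, Et3N) returns to 19.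

Step 2. The benzylic Grignard reagent may add with poor enantiofacial control or attack the carbonyl group directly. The fallback sets out from 2 and 3 and comes back at 6, and replaces catalyst control by resolution. The same conjugate addition and methylation are run with CuBr·SMe2 alone (no chiral ligand) to give the racemic ketone F1, whose enantiomers are separated by preparative chromatography on a chiral stationary phase; the (5R) enantiomer is 6.

Step 11. The C5 radical may rearrange through the homoallylic C1=C2 bond (three-membered ring closure and reopening), and the tin radical may add to the terminal alkene. The fallback sets out from 19 and comes back at 25, and removes both alkenes before the radical is made. Hydroboration–oxidation of 19 (9-BBN; H2O2, NaOH) gives the diol F4. Hydrogenation over RhCl(PPh3)3 gives the ring-A-saturated diol F5. Silylation of the primary hydroxyl (t-BuMe2SiCl, imidazole) gives the silyl ether F6. Acylation (KN(SiMe3)2; ClC(O)CO2Me) gives the oxalate F7. Bu3SnH/AIBN gives the trans-fused silyl ether F8, and Bu4NF returns to 25.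

**Further compounds**
F1 | step 2 | racemic 5-(5-bromo-2-methoxybenzyl)-4-methoxy-4,6-dimethylcyclohex-2-en-1-one | CC1C(Cc2cc(Br)ccc2OC)C(C)(OC)C=CC1=O
F2 | step 9 | bromo ten-membered ketone (aryl bromide analogue of 18) | C=CC[C@@]1(C)CC/C=C(C)\[C@@H](Cc2cc(Br)ccc2OC)/C(C)=C\CC1=O
F3 | step 9 | bromo cis-decalinol (aryl bromide analogue of 19) | C=CC[C@@]1(C)CC=C[C@]2(C)[C@@H](Cc3cc(Br)ccc3OC)C(C)=CC[C@]12O
F4 | step 11 | diol: 4β-(3-hydroxypropyl) analogue of 19 | OCCC[C@@]1(C)CC=C[C@]2(C)[C@@H](Cc3cc(C(=O)OC)ccc3OC)C(C)=CC[C@]12O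
F5 | step 11 | ring-A-saturated diol | OCCC[C@@]1(C)CCC[C@]2(C)[C@@H](Cc3cc(C(=O)OC)ccc3OC)C(C)=CC[C@]12O
F6 | step 11 | primary tert-butyldimethylsilyl ether of F5 | CC(C)(C)[Si](C)(C)OCCC[C@@]1(C)CCC[C@]2(C)[C@@H](Cc3cc(C(=O)OC)ccc3OC)C(C)=CC[C@]12O
F7 | step 11 | methyl oxalate of F6 | CC(C)(C)[Si](C)(C)OCCC[C@@]1(C)CCC[C@]2(C)[C@@H](Cc3cc(C(=O)OC)ccc3OC)C(C)=CC[C@]12OC(=O)C(=O)OC
F8 | step 11 | trans-fused silyl ether (silyl ether of 25) | CC(C)(C)[Si](C)(C)OCCC[C@@]1(C)CCC[C@]2(C)[C@@H](Cc3cc(C(=O)OC)ccc3OC)C(C)=CC[C@@H]12
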